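**Retrosynthetic overview**

1. The target is numbered as a 6-oxabicyclo[3.2.1]octan-7-one: C1 (quaternary; carries lactone carbonyl C7 and the butenolide-ethyl chain), C2 (CH–CH3), C3, C4, C5 (O6 and isopropenyl), C8 (propanoate chain). Late disconnections are a Negishi C(sp3)–C(sp2) bond to 3-bromofuran-2(5H)-one, and the C5–O6 lactone bond plus isopropenyl group, which come from organocerium addition to a C5 ketone and lactonization onto the C1 carboxyl.
2. Key disconnection: C1–C2, made by an Ireland–Claisen ring contraction of a six-membered lactone (oxan-2-one) whose ring oxygen sits on C4 and whose carbinol carbon carries an (E)-prop-1-enyl group (C3=C2–CH3); the C3=C4 alkene that results is hydrogenated later.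
3. Enabling feature: C1 is the α-carbon of carbonyl C7, and C2, C3, C4 are the next three carbons of the cyclohexane ring, so C7(=O)–C1–C2–C3=C4 is a γ,δ-unsaturated acid (Claisen retron). Ring atoms C8 and C5 tie the enolate carbon C1 and the ester oxygen on C4 into a δ-lactone that can rearrange only through a boat.
4. The δ-lactone comes from (E)-but-2-enal: asymmetric γ-alkoxyallylboration (both C–O stereocenters), acrylate ring-closing metathesis, anti vinylcuprate addition (C8 stereocenter), enolate alkylation.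
5. Ring order: dihydropyranone (metathesis), then cyclohexene (Claisen; the lactone ring is consumed), then bridged γ-lactone (ketone addition and lactonization); the butenolide is attached preformed.

Key step: step 6

Remark: 3-(methoxymethoxy)prop-1-ene, tert-butyl(2-iodoethoxy)diphenylsilane and 3-bromofuran-2(5H)-one are taken as purchasable building blocks; the lactone α-carbon is alkylated without regard to its configuration because the key step erases it.

**Route**

Step 1
Reactants: 1 (E)-but-2-enal; 2 3-(methoxymethoxy)prop-1-ene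
Product: 4 (3S,4S,5E)-3-(methoxymethoxy)hepta-1,5-dien-4-ol, via alkoxyallylborane 3 (not isolated)
Conditions: 2, sec-BuLi, THF, −78 °C; (+)-Ipc2BOMe; BF3·OEt2; then 1, −78 °C; NaOH, H2O2, 0 °C to rt
Reagents that add atoms: none
Why: Brown asymmetric γ-alkoxyallylboration, in which the Z-configured allylborane 3 adds 1,2 to the enal through a closed chair six-membered transition state, so that the Z geometry gives the syn mono-protected diol and the isopinocampheyl groups derived from (−)-α-pinene select the aldehyde face that leads to the (3S,4S) isomer.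

Step 2
Reactants: 4 (3S,4S,5E)-3-(methoxymethoxy)hepta-1,5-dien-4-ol
Product: 5 (3S,4S,5E)-3-(methoxymethoxy)hepta-1,5-dien-4-yl prop-2-enoate
Conditions: acryloyl chloride, Et3N, DMAP (cat.), CH2Cl2, 0 °C
Reagents that add atoms: acryloyl chloride, C=CC(=O)Cl
Why: Standard O-acylation of a secondary allylic alcohol with an acid chloride under amine/DMAP catalysis, which touches no stereocenter.

Step 3
Reactants: 5 (3S,4S,5E)-3-(methoxymethoxy)hepta-1,5-dien-4-yl prop-2-enoate
Product: 6 (5S,6S)-5-(methoxymethoxy)-6-[(1E)-prop-1-en-1-yl]-5,6-dihydro-2H-pyran-2-one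
Conditions: second-generation Grubbs catalyst RuCl2(=CHPh)(H2IMes)(PCy3) (5 mol%), CH2Cl2 (dilute), 40 °C
Reagents that add atoms: none
Why: Ring-closing metathesis of an acrylate onto a terminal vinyl group, in which the ruthenium carbene loads on the monosubstituted alkene and closes the six-membered unsaturated lactone faster than it engages the 1,2-disubstituted propenyl group, leaving both stereocenters untouched.

Step 4
Reactants: 6 (5S,6S)-5-(methoxymethoxy)-6-[(1E)-prop-1-en-1-yl]-5,6-dihydro-2H-pyran-2-one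
Product: 8 (4S,5S,6S)-4-ethenyl-5-(methoxymethoxy)-6-[(1E)-prop-1-en-1-yl]oxan-2-one, via silyl ketene acetal 7 (not isolated)
Conditions: vinylmagnesium bromide, CuBr·SMe2 (10 mol%), TMSCl, THF, −78 °C; then 1 M HCl, 0 °C
Reagents that add atoms: vinylmagnesium bromide, C=C[Mg]Br
Why: Copper-catalyzed, TMSCl-accelerated conjugate addition of a Grignard reagent to an α,β-unsaturated δ-lactone, in which the vinyl group enters C4 anti to the cis-disposed C5 alkoxy and C6 propenyl groups (4,5-trans) and the silyl ketene acetal 7 is hydrolysed on work-up.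

Step 5
Reactants: 8 (4S,5S,6S)-4-ethenyl-5-(methoxymethoxy)-6-[(1E)-prop-1-en-1-yl]oxan-2-one; 9 tert-butyl(2-iodoethoxy)diphenylsilane
Product: 10 (3R,4R,5S,6S)-3-[2-(tert-butyldiphenylsilyloxy)ethyl]-4-ethenyl-5-(methoxymethoxy)-6-[(1E)-prop-1-en-1-yl]oxan-2-one
Conditions: LiN(iPr)2, THF, −78 °C; then 9, DMPU, −78 to −20 °C
Reagents that add atoms: none
Why: Alkylation of a δ-lactone lithium enolate with a primary iodide, in which the electrophile should approach anti to the C4 vinyl group (the 3,4-trans epimer is drawn), although the C3 configuration is immaterial because the next step erases it.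

Step 6
Reactants: 10 (3R,4R,5S,6S)-3-[2-(tert-butyldiphenylsilyloxy)ethyl]-4-ethenyl-5-(methoxymethoxy)-6-[(1E)-prop-1-en-1-yl]oxan-2-one
Product: 13 (1R,2R,5R,6R)-1-[2-(tert-butyldiphenylsilyloxy)ethyl]-6-ethenyl-5-(methoxymethoxy)-2-methylcyclohex-3-ene-1-carboxylic acid, via silyl ketene acetal 11 (not isolated), via silyl ester 12 (not isolated)
Conditions: LiN(iPr)2, TMSCl, Et3N, THF, −78 °C to rt; PhMe, 110 °C; then 1 M HCl, THF, 0 °C
Reagents that add atoms: none
Why: LiN(iPr)2 removes the only lactone α-hydrogen (C3) and TMSCl traps the enolate as the endocyclic silyl ketene acetal 11, which on heating undergoes a concerted suprafacial [3,3] shift in which the C6–O bond breaks and the bond between C3 and the propenyl terminus forms, giving silyl ester 12 and, after hydrolysis, acid 13. The closest known reaction type is the Ireland–Claisen rearrangement of silyl ketene acetals of lactones that carry an alkenyl group on the carbinol carbon, which turns six- and seven-membered lactones into cycloalkene carboxylic acids. The cyclohexene closes in a pericyclic mode: the two-carbon bridge C4–C5 of the lactone rules out a chair and enforces a boat, bicyclo[2.2.2]octane-like six-centre transition state in which the propenyl terminus swings over the ketene acetal carbon. The quaternary carbon (C1 of 13) is set by suprafacial transfer from the C6–O stereocenter made in step 1, because the new bond must form on the lactone face that carries the propenyl group, which puts the carboxyl cis to the former C4 vinyl group and trans to the C5 oxygen. The methyl-bearing carbon (C2 of 13) is set by the E geometry of the propenyl group, which in the boat places the methyl cis to the carboxyl. The step needs enolization at the lactone α-carbon only (there is no other acidic C–H and no β-leaving group) and reaction through the single boat available, while ketene acetal geometry is no issue because that double bond is endocyclic.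

Step 7
Reactants: 13 (1R,2R,5R,6R)-1-[2-(tert-butyldiphenylsilyloxy)ethyl]-6-ethenyl-5-(methoxymethoxy)-2-methylcyclohex-3-ene-1-carboxylic acid
Product: 14 (1R,2R,5R,6R)-1-[2-(tert-butyldiphenylsilyloxy)ethyl]-6-[(1E)-3-methoxy-3-oxoprop-1-en-1-yl]-5-(methoxymethoxy)-2-methylcyclohex-3-ene-1-carboxylic acid
Conditions: methyl acrylate (excess), second-generation Grubbs catalyst (5–10 mol%), CH2Cl2, 40 °C
Reagents that add atoms: methyl acrylate, C=CC(=O)OC
Why: Olefin cross-metathesis between the terminal vinyl group and excess methyl acrylate should give the E-enoate, the unstrained cis-cyclohexene being inert to the ruthenium carbene and no stereocenter being affected.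

Step 8
Reactants: 14 (1R,2R,5R,6R)-1-[2-(tert-butyldiphenylsilyloxy)ethyl]-6-[(1E)-3-methoxy-3-oxoprop-1-en-1-yl]-5-(methoxymethoxy)-2-methylcyclohex-3-ene-1-carboxylic acid
Product: 15 (1R,2R,3R,6R)-1-[2-(tert-butyldiphenylsilyloxy)ethyl]-3-(methoxymethoxy)-2-(3-methoxy-3-oxopropyl)-6-methylcyclohexane-1-carboxylic acid
Conditions: H2 (1 atm), Pd/C, EtOAc, rt
Reagents that add atoms: none
Why: Heterogeneous catalytic hydrogenation saturates the ring alkene and the enoate in one operation without creating a stereocenter, the silyl ether, the acetal and the ester being stable in ethyl acetate.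

Step 9
Reactants: 15 (1R,2R,3R,6R)-1-[2-(tert-butyldiphenylsilyloxy)ethyl]-3-(methoxymethoxy)-2-(3-methoxy-3-oxopropyl)-6-methylcyclohexane-1-carboxylic acid
Product: 16 (1R,2R,3R,6R)-1-[2-(tert-butyldiphenylsilyloxy)ethyl]-3-hydroxy-2-(3-methoxy-3-oxopropyl)-6-methylcyclohexane-1-carboxylic acid
Conditions: ZnBr2, n-PrSH, CH2Cl2, 0 °C
Reagents that add atoms: none
Why: Lewis acid/thiol cleavage of the methoxymethyl ether, in which ZnBr2 activates the acetal and the thiol takes up the methoxymethyl group, should leave the silyl ether, the acid and the ester intact, and the alcohol (trans to the carboxyl, so unable to form the bridged lactone) is carried on at once so that it cannot close onto the side-chain ester.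

Step 10
Reactants: 16 (1R,2R,3R,6R)-1-[2-(tert-butyldiphenylsilyloxy)ethyl]-3-hydroxy-2-(3-methoxy-3-oxopropyl)-6-methylcyclohexane-1-carboxylic acid
Product: 17 (1R,2R,6R)-1-[2-(tert-butyldiphenylsilyloxy)ethyl]-2-(3-methoxy-3-oxopropyl)-6-methyl-3-oxocyclohexane-1-carboxylic acid
Conditions: Dess–Martin periodinane, NaHCO3, CH2Cl2, 0 °C to rt
Reagents that add atoms: none
Why: Dess–Martin oxidation of the secondary alcohol to the ketone under buffered conditions, the C2 stereocenter next to the new ketone already carrying its side chain in the thermodynamically preferred equatorial position.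

Step 11
Reactants: 17 (1R,2R,6R)-1-[2-(tert-butyldiphenylsilyloxy)ethyl]-2-(3-methoxy-3-oxopropyl)-6-methyl-3-oxocyclohexane-1-carboxylic acid
Product: 19 methyl 3-[(1R,2R,5S,8R)-1-[2-(tert-butyldiphenylsilyloxy)ethyl]-2-methyl-7-oxo-5-(prop-1-en-2-yl)-6-oxabicyclo[3.2.1]octan-8-yl]propanoate, via hydroxy acid 18 (not isolated)
Conditions: isopropenylmagnesium bromide, CeCl3 (anhydrous), THF, −78 °C; 1 M HCl, 0 °C; then camphorsulfonic acid (cat.), CH2Cl2, rt
Reagents that add atoms: isopropenylmagnesium bromide, CC(=C)[Mg]Br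
Why: Organocerium 1,2-addition followed by acid-promoted γ-lactonization, in which the first equivalent of reagent deprotonates the acid, the axial C1 carboxylate blocks axial approach so that the isopropenyl group enters C3 equatorially and the new hydroxyl is axial and syn to the carboxyl (3S), and this 1,3-diaxial hydroxy acid 18 should close to the bridged lactone faster than the hydroxyl can attack the side-chain methyl ester.

Step 12
Reactants: 19 methyl 3-[(1R,2R,5S,8R)-1-[2-(tert-butyldiphenylsilyloxy)ethyl]-2-methyl-7-oxo-5-(prop-1-en-2-yl)-6-oxabicyclo[3.2.1]octan-8-yl]propanoate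
Product: 20 methyl 3-[(1R,2R,5S,8R)-1-(2-hydroxyethyl)-2-methyl-7-oxo-5-(prop-1-en-2-yl)-6-oxabicyclo[3.2.1]octan-8-yl]propanoate
Conditions: HF·pyridine, pyridine, THF, 0 °C to rt
Reagents that add atoms: none
Why: Fluoride cleavage of the silyl ether under buffered, non-basic conditions, chosen so that no alkoxide forms that could open the bridged lactone by transacylation to a spiro γ-lactone.

Step 13
Reactants: 20 methyl 3-[(1R,2R,5S,8R)-1-(2-hydroxyethyl)-2-methyl-7-oxo-5-(prop-1-en-2-yl)-6-oxabicyclo[3.2.1]octan-8-yl]propanoate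
Product: 21 methyl 3-[(1R,2R,5S,8R)-1-(2-iodoethyl)-2-methyl-7-oxo-5-(prop-1-en-2-yl)-6-oxabicyclo[3.2.1]octan-8-yl]propanoate
Conditions: I2, PPh3, imidazole, CH2Cl2, 0 °C
Reagents that add atoms: iodine, II
Why: Appel-type iodination of the primary alcohol by SN2 displacement of the alkoxyphosphonium ion under neutral conditions that again avoid transacylation.

Step 14
Reactants: 21 methyl 3-[(1R,2R,5S,8R)-1-(2-iodoethyl)-2-methyl-7-oxo-5-(prop-1-en-2-yl)-6-oxabicyclo[3.2.1]octan-8-yl]propanoate; 22 3-bromofuran-2(5H)-one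
Product: 24 methyl 3-[(1R,2R,5S,8R)-2-methyl-7-oxo-1-[2-(2-oxo-2,5-dihydrofuran-3-yl)ethyl]-5-(prop-1-en-2-yl)-6-oxabicyclo[3.2.1]octan-8-yl]propanoate, via alkylzinc iodide 23 (not isolated)
Conditions: Zn dust, LiCl, THF, 40 °C; then 22, Pd(OAc)2 (2 mol%), SPhos (4 mol%), THF, rt
Reagents that add atoms: none
Why: Negishi sp3–sp2 cross-coupling, in which LiCl-assisted zinc insertion into the primary iodide gives the alkylzinc iodide 23 that tolerates lactone, ester and alkene, and Pd/SPhos-catalyzed coupling with the α-bromobutenolide should attach the ring at its C3 without touching any stereocenter.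

**Compound list**

1 | (E)-but-2-enal | C/C=C/C=O | starting material
2 | 3-(methoxymethoxy)prop-1-ene | C=CCOCOC | starting material
3 | [(2Z)-3-(methoxymethoxy)prop-2-en-1-yl]bis(isopinocampheyl)borane, isopinocampheyl groups from (−)-α-pinene (not isolated) | COCO/C=C\CB([C@H]1C[C@H]2C[C@@H]([C@@H]1C)C2(C)C)[C@H]1C[C@H]2C[C@@H]([C@@H]1C)C2(C)C | intermediate
4 | (3S,4S,5E)-3-(methoxymethoxy)hepta-1,5-dien-4-ol | C/C=C/[C@H](O)[C@@H](OCOC)C=C | intermediate
5 | (3S,4S,5E)-3-(methoxymethoxy)hepta-1,5-dien-4-yl prop-2-enoate | C/C=C/[C@H](OC(=O)C=C)[C@@H](OCOC)C=C | intermediate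
6 | (5S,6S)-5-(methoxymethoxy)-6-[(1E)-prop-1-en-1-yl]-5,6-dihydro-2H-pyran-2-one | C/C=C/[C@@H]1OC(=O)C=C[C@@H]1OCOC | intermediate
7 | {[(2S,3S,4R)-4-ethenyl-3-(methoxymethoxy)-2-[(1E)-prop-1-en-1-yl]-3,4-dihydro-2H-pyran-6-yl]oxy}trimethylsilane (not isolated) | C/C=C/[C@@H]1OC(O[Si](C)(C)C)=C[C@@H](C=C)[C@@H]1OCOC | intermediate
8 | (4S,5S,6S)-4-ethenyl-5-(methoxymethoxy)-6-[(1E)-prop-1-en-1-yl]oxan-2-one | C/C=C/[C@@H]1OC(=O)C[C@@H](C=C)[C@@H]1OCOC | intermediate
9 | tert-butyl(2-iodoethoxy)diphenylsilane | ICCO[Si](c1ccccc1)(c1ccccc1)C(C)(C)C | starting material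
10 | (3R,4R,5S,6S)-3-[2-(tert-butyldiphenylsilyloxy)ethyl]-4-ethenyl-5-(methoxymethoxy)-6-[(1E)-prop-1-en-1-yl]oxan-2-one | C/C=C/[C@@H]1OC(=O)[C@H](CCO[Si](c2ccccc2)(c2ccccc2)C(C)(C)C)[C@@H](C=C)[C@@H]1OCOC | intermediate
11 | tert-butyl{2-[(2S,3S,4R)-4-ethenyl-3-(methoxymethoxy)-2-[(1E)-prop-1-en-1-yl]-6-(trimethylsilyloxy)-3,4-dihydro-2H-pyran-5-yl]ethoxy}diphenylsilane (not isolated) | C/C=C/[C@@H]1OC(O[Si](C)(C)C)=C(CCO[Si](c2ccccc2)(c2ccccc2)C(C)(C)C)[C@@H](C=C)[C@@H]1OCOC | intermediate
12 | trimethylsilyl (1R,2R,5R,6R)-1-[2-(tert-butyldiphenylsilyloxy)ethyl]-6-ethenyl-5-(methoxymethoxy)-2-methylcyclohex-3-ene-1-carboxylate (not isolated) | C[Si](C)(C)OC(=O)[C@]1(CCO[Si](c2ccccc2)(c2ccccc2)C(C)(C)C)[C@H](C)C=C[C@@H](OCOC)[C@@H]1C=C | intermediate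
13 | (1R,2R,5R,6R)-1-[2-(tert-butyldiphenylsilyloxy)ethyl]-6-ethenyl-5-(methoxymethoxy)-2-methylcyclohex-3-ene-1-carboxylic acid | OC(=O)[C@]1(CCO[Si](c2ccccc2)(c2ccccc2)C(C)(C)C)[C@H](C)C=C[C@@H](OCOC)[C@@H]1C=C | intermediate
14 | (1R,2R,5R,6R)-1-[2-(tert-butyldiphenylsilyloxy)ethyl]-6-[(1E)-3-methoxy-3-oxoprop-1-en-1-yl]-5-(methoxymethoxy)-2-methylcyclohex-3-ene-1-carboxylic acid | OC(=O)[C@]1(CCO[Si](c2ccccc2)(c2ccccc2)C(C)(C)C)[C@H](C)C=C[C@@H](OCOC)[C@@H]1/C=C/C(=O)OC | intermediate
15 | (1R,2R,3R,6R)-1-[2-(tert-butyldiphenylsilyloxy)ethyl]-3-(methoxymethoxy)-2-(3-methoxy-3-oxopropyl)-6-methylcyclohexane-1-carboxylic acid | OC(=O)[C@]1(CCO[Si](c2ccccc2)(c2ccccc2)C(C)(C)C)[C@H](C)CC[C@@H](OCOC)[C@@H]1CCC(=O)OC | intermediate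
16 | (1R,2R,3R,6R)-1-[2-(tert-butyldiphenylsilyloxy)ethyl]-3-hydroxy-2-(3-methoxy-3-oxopropyl)-6-methylcyclohexane-1-carboxylic acid | OC(=O)[C@]1(CCO[Si](c2ccccc2)(c2ccccc2)C(C)(C)C)[C@H](C)CC[C@@H](O)[C@@H]1CCC(=O)OC | intermediate
17 | (1R,2R,6R)-1-[2-(tert-butyldiphenylsilyloxy)ethyl]-2-(3-methoxy-3-oxopropyl)-6-methyl-3-oxocyclohexane-1-carboxylic acid | OC(=O)[C@]1(CCO[Si](c2ccccc2)(c2ccccc2)C(C)(C)C)[C@H](C)CCC(=O)[C@@H]1CCC(=O)OC | intermediate
18 | (1R,2R,3S,6R)-1-[2-(tert-butyldiphenylsilyloxy)ethyl]-3-hydroxy-2-(3-methoxy-3-oxopropyl)-6-methyl-3-(prop-1-en-2-yl)cyclohexane-1-carboxylic acid (not isolated) | OC(=O)[C@]1(CCO[Si](c2ccccc2)(c2ccccc2)C(C)(C)C)[C@H](C)CC[C@@](O)(C(C)=C)[C@@H]1CCC(=O)OC | intermediate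
19 | methyl 3-[(1R,2R,5S,8R)-1-[2-(tert-butyldiphenylsilyloxy)ethyl]-2-methyl-7-oxo-5-(prop-1-en-2-yl)-6-oxabicyclo[3.2.1]octan-8-yl]propanoate | C=C(C)[C@@]12CC[C@@H](C)[C@@](CCO[Si](c3ccccc3)(c3ccccc3)C(C)(C)C)(C(=O)O1)[C@H]2CCC(=O)OC | intermediate
20 | methyl 3-[(1R,2R,5S,8R)-1-(2-hydroxyethyl)-2-methyl-7-oxo-5-(prop-1-en-2-yl)-6-oxabicyclo[3.2.1]octan-8-yl]propanoate | C=C(C)[C@@]12CC[C@@H](C)[C@@](CCO)(C(=O)O1)[C@H]2CCC(=O)OC | intermediate
21 | methyl 3-[(1R,2R,5S,8R)-1-(2-iodoethyl)-2-methyl-7-oxo-5-(prop-1-en-2-yl)-6-oxabicyclo[3.2.1]octan-8-yl]propanoate | C=C(C)[C@@]12CC[C@@H](C)[C@@](CCI)(C(=O)O1)[C@H]2CCC(=O)OC | intermediate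
22 | 3-bromofuran-2(5H)-one | O=C1OCC=C1Br | starting material
23 | {2-[(1R,2R,5S,8R)-8-(3-methoxy-3-oxopropyl)-2-methyl-7-oxo-5-(prop-1-en-2-yl)-6-oxabicyclo[3.2.1]octan-1-yl]ethyl}zinc iodide (not isolated) | C=C(C)[C@@]12CC[C@@H](C)[C@@](CC[Zn]I)(C(=O)O1)[C@H]2CCC(=O)OC | intermediate
24 | methyl 3-[(1R,2R,5S,8R)-2-methyl-7-oxo-1-[2-(2-oxo-2,5-dihydrofuran-3-yl)ethyl]-5-(prop-1-en-2-yl)-6-oxabicyclo[3.2.1]octan-8-yl]propanoate | C=C(C)[C@@]12CC[C@@H](C)[C@@](CCC3=CCOC3=O)(C(=O)O1)[C@H]2CCC(=O)OC | target

**Step count and risks**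

Total step count: 14. Longest linear sequence: 14 steps (from 1 and 2 to 24).

Steps most likely to fail:

Step 6. The rearrangement may stall or be diverted: enolization of the α-branched lactone can be incomplete, the ketene acetal can be lost by C-silylation or fragmentation, and the boat transition state is congested because the new quaternary carbon is flanked by two tertiary carbons. Fallback: set out from silyl ketene acetal 7, which step 4 already generates. Instead of being hydrolysed, the crude acetal is heated in toluene, where the same boat Ireland–Claisen rearrangement has to form only a tertiary carbon and should give trimethylsilyl (1R,2R,5R,6R)-6-ethenyl-5-(methoxymethoxy)-2-methylcyclohex-3-ene-1-carboxylate F1, hydrolysed on work-up to (1R,2R,5R,6R)-6-ethenyl-5-(methoxymethoxy)-2-methylcyclohex-3-ene-1-carboxylic acid F2. The quaternary carbon is then made by alkylation of the carboxylic acid dianion (LiN(iPr)2, 2.2 equiv, THF/DMPU) with iodide 9, which should enter anti to the flanking methyl and vinyl groups and give 13, where the route is rejoined.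

Step 7. Cross-metathesis may be too slow: the vinyl group sits next to the quaternary carbon and the catalyst may decay before conversion. Fallback: set out from 13 and replace metathesis by hydrozirconation and carbonylation. Cp2Zr(H)Cl (one extra equivalent to mask the acid as its zirconium carboxylate) adds only to the terminal vinyl group, CO (1 atm) inserts to the acylzirconium, and N-bromosuccinimide followed by MeOH releases the methyl ester, giving (1R,2R,5R,6R)-1-[2-(tert-butyldiphenylsilyloxy)ethyl]-5-(methoxymethoxy)-6-(3-methoxy-3-oxopropyl)-2-methylcyclohex-3-ene-1-carboxylic acid F3. Hydrogenation of the ring alkene (H2, Pd/C, EtOAc) then gives 15, where the route is rejoined.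

Step 11. The carbonyl addition may show poor facial selectivity, the hindered ketone may enolize instead of adding, or the new hydroxyl may close onto the wrong ester. Fallback: set out from 17 and make the lactone C–O bond by cation capture instead of relying on the facial selectivity of the addition. The crude carbinol mixture, which would contain 18 and its C3 epimer (1R,2R,3R,6R)-1-[2-(tert-butyldiphenylsilyloxy)ethyl]-3-hydroxy-2-(3-methoxy-3-oxopropyl)-6-methyl-3-(prop-1-en-2-yl)cyclohexane-1-carboxylic acid F4, is not separated but treated with CF3CO2H in CH2Cl2 at 0 °C. Ionization of the tertiary allylic alcohol gives a planar cation that the axial carboxyl on the neighbouring ring position can capture only from its own face, so both epimers should converge on 19, where the route is rejoined.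

Further compounds
F1 | step 6 | trimethylsilyl (1R,2R,5R,6R)-6-ethenyl-5-(methoxymethoxy)-2-methylcyclohex-3-ene-1-carboxylate | C[Si](C)(C)OC(=O)[C@@H]1[C@H](C)C=C[C@@H](OCOC)[C@@H]1C=C
F2 | step 6 | (1R,2R,5R,6R)-6-ethenyl-5-(methoxymethoxy)-2-methylcyclohex-3-ene-1-carboxylic acid | OC(=O)[C@@H]1[C@H](C)C=C[C@@H](OCOC)[C@@H]1C=C
F3 | step 7 | (1R,2R,5R,6R)-1-[2-(tert-butyldiphenylsilyloxy)ethyl]-5-(methoxymethoxy)-6-(3-methoxy-3-oxopropyl)-2-methylcyclohex-3-ene-1-carboxylic acid | OC(=O)[C@]1(CCO[Si](c2ccccc2)(c2ccccc2)C(C)(C)C)[C@H](C)C=C[C@@H](OCOC)[C@@H]1CCC(=O)OC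
F4 | step 11 | (1R,2R,3R,6R)-1-[2-(tert-butyldiphenylsilyloxy)ethyl]-3-hydroxy-2-(3-methoxy-3-oxopropyl)-6-methyl-3-(prop-1-en-2-yl)cyclohexane-1-carboxylic acid | OC(=O)[C@]1(CCO[Si](c2ccccc2)(c2ccccc2)C(C)(C)C)[C@H](C)CC[C@](O)(C(C)=C)[C@@H]1CCC(=O)OC
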